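**Retrosynthetic overview**
1. Target 16 ⇐ ketone 14 by hydroxyl-directed 1,3-anti reduction (sets C2) and desilylation; the myristate already sits on O3.
2. 14 ⇐ C3–C4 disconnection: anti-selective enamine aldol of 2-oxopropyl tetradecanoate 13 (hydroxyacetone + tetradecanoyl chloride) with β-silyloxy aldehyde 10 (sets C3 and C4).
3. 10 ⇐ C5–C6 disconnection: catalytic enantioselective acetaldehyde cross-aldol on bis-oxazole aldehyde 7 (sets C6, the first stereocenter).
4. 7 ⇐ ester 6 ⇐ amide 3 + ethyl bromopyruvate 4: ring B (the 2,4-disubstituted oxazole) is the only ring built; ring A (the oxazol-5-yl ring) is bought in acid 1.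

Assumption: 2-(1,3-oxazol-5-yl)acetic acid (1) is treated as a purchasable catalogue building block; chain carbons are numbered from the methyl end (C1 = CH3, C3 = ester carbon, C6 = carbinol on ring B).

**Route**

Step 1
Reactants: 1 2-(1,3-oxazol-5-yl)acetic acid
Product: 3 2-(1,3-oxazol-5-yl)acetamide, via acyl imidazolide 2 (not isolated)
Conditions: 1,1'-carbonyldiimidazole (CDI, 1.1 equiv), THF, rt, 1 h; then 28% aq. NH3, 0 °C to rt
Reagents that add atoms: ammonia, N; 1,1'-carbonyldiimidazole, O=C(n1ccnc1)n1ccnc1 (supplies the imidazole of 2 only)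
Why: Nucleophilic acyl substitution, with the acid activated as its acyl imidazolide and then opened by ammonia; no stereocenter is involved.

Step 2
Reactants: 3 2-(1,3-oxazol-5-yl)acetamide; 4 ethyl bromopyruvate
Product: 6 ethyl 2-(1,3-oxazol-5-ylmethyl)-1,3-oxazole-4-carboxylate, via hydroxyoxazoline 5 (not isolated)
Conditions: NaHCO3 (4 equiv), THF, 65 °C; then (CF3CO)2O, THF, 0 °C to rt
Reagents that add atoms: none
Why: Hantzsch-type (Blümlein–Lewy) oxazole synthesis, in which O-alkylation of the amide by the bromoketone and N-attack on the ketone give the 4-hydroxyoxazoline that trifluoroacetic anhydride dehydrates to aromatic ring B; no stereocenter remains.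

Step 3
Reactants: 6 ethyl 2-(1,3-oxazol-5-ylmethyl)-1,3-oxazole-4-carboxylate
Product: 7 2-(1,3-oxazol-5-ylmethyl)-1,3-oxazole-4-carbaldehyde
Conditions: i-Bu2AlH (1.2 equiv), CH2Cl2, −78 °C; aq. potassium sodium tartrate work-up
Reagents that add atoms: none
Why: Partial hydride reduction of an ester, where the tetrahedral aluminium hemiacetal is stable at −78 °C and releases the aldehyde only on work-up; this is routine for oxazole-4-carboxylates.

Step 4
Reactants: 7 2-(1,3-oxazol-5-ylmethyl)-1,3-oxazole-4-carbaldehyde; 8 acetaldehyde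
Product: 10 (3R)-3-[(tert-butyldimethylsilyl)oxy]-3-[2-(1,3-oxazol-5-ylmethyl)-1,3-oxazol-4-yl]propanal, via hydroxy aldehyde 9 (not isolated)
Conditions: (S)-α,α-bis[3,5-bis(trifluoromethyl)phenyl]-2-pyrrolidinemethanol (10 mol%), MeCHO (5 equiv), DMF, 4 °C; excess MeCHO evaporated; then imidazole, TBSCl, 0 °C to rt
Reagents that add atoms: tert-butyldimethylsilyl chloride, CC(C)(C)[Si](C)(C)Cl
Why: Diarylprolinol-catalysed enamine cross-aldol of acetaldehyde, in which the catalyst hydroxyl hydrogen-bonds aldehyde 7 and directs the acetaldehyde enamine to its Re face to give the (R)-carbinol (first stereocenter, catalyst-set), and in-situ silylation protects the dehydration-prone β-hydroxy aldehyde.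

Step 5
Reactants: 11 hydroxyacetone (1-hydroxypropan-2-one); 12 tetradecanoyl chloride
Product: 13 2-oxopropyl tetradecanoate
Conditions: Et3N, DMAP (5 mol%), CH2Cl2, 0 °C to rt
Reagents that add atoms: none
Why: DMAP-catalysed O-acylation of a primary alcohol by an acid chloride; no stereocenter is involved.

Step 6
Reactants: 10 (3R)-3-[(tert-butyldimethylsilyl)oxy]-3-[2-(1,3-oxazol-5-ylmethyl)-1,3-oxazol-4-yl]propanal; 13 2-oxopropyl tetradecanoate
Product: 14 (3S,4S,6R)-6-[(tert-butyldimethylsilyl)oxy]-4-hydroxy-6-[2-(1,3-oxazol-5-ylmethyl)-1,3-oxazol-4-yl]-2-oxohexan-3-yl tetradecanoate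
Conditions: (S)-N-[(4-dodecylphenyl)sulfonyl]pyrrolidine-2-carboxamide (20 mol%), 13 (4 equiv), H2O (1 equiv), ClCH2CH2Cl, 4 °C, 10 added over 12 h
Reagents that add atoms: none
Why: Proposed new method: an enamine aldol with a fatty α-acyloxy ketone (13) as the donor, which to my knowledge has not been demonstrated; the secondary amine forms the enamine toward the more acidic acyloxy-bearing CH2 with the acyloxy group trans to nitrogen (E geometry, avoiding allylic strain with the pyrrolidine), the tertiary enamine cannot undergo O-to-N acyl transfer, and the acidic sulfonamide N–H hydrogen-bonds the aldehyde of 10 in a chair-like Houk–List transition state so that its Re face is attacked, giving the 3,4-anti (3S,4S) aldol under catalyst control with the myristate already on O3; the closest known reaction type is the L-proline-catalysed anti-selective aldol of hydroxyacetone (and of methoxy- and chloroacetone) with aldehydes.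

Step 7
Reactants: 14 (3S,4S,6R)-6-[(tert-butyldimethylsilyl)oxy]-4-hydroxy-6-[2-(1,3-oxazol-5-ylmethyl)-1,3-oxazol-4-yl]-2-oxohexan-3-yl tetradecanoate
Product: 16 (2S,3R,4S,6R)-2,4,6-trihydroxy-6-[2-(1,3-oxazol-5-ylmethyl)-1,3-oxazol-4-yl]hexan-3-yl tetradecanoate, via silyl ether diol 15 (not isolated)
Conditions: Me4NBH(OAc)3 (5 equiv), MeCN/AcOH 1:1, −30 to −20 °C; then 48% aq. HF, 0 °C to rt; pH 7 buffer work-up
Reagents that add atoms: none
Why: Evans–Saksena hydroxyl-directed reduction, in which the C4 hydroxyl binds boron and delivers hydride intramolecularly through a chair-like transition state to give the 2,4-anti diol (C2 = S), a sense reinforced by polar Felkin–Anh control from the C3 acyloxy group, and aqueous HF then cleaves the TBS ether under acidic conditions that disfavour acyl migration.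

**Compound list**
1 | 2-(1,3-oxazol-5-yl)acetic acid | OC(=O)Cc1cnco1 | starting material
2 | 1-[(1,3-oxazol-5-yl)acetyl]-1H-imidazole | O=C(Cc1cnco1)n1ccnc1 | intermediate
3 | 2-(1,3-oxazol-5-yl)acetamide | NC(=O)Cc1cnco1 | intermediate
4 | ethyl bromopyruvate (ethyl 3-bromo-2-oxopropanoate) | CCOC(=O)C(=O)CBr | starting material
5 | ethyl 4-hydroxy-2-(1,3-oxazol-5-ylmethyl)-4,5-dihydro-1,3-oxazole-4-carboxylate (racemic) | CCOC(=O)C1(O)COC(Cc2cnco2)=N1 | intermediate
6 | ethyl 2-(1,3-oxazol-5-ylmethyl)-1,3-oxazole-4-carboxylate | CCOC(=O)c1coc(Cc2cnco2)n1 | intermediate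
7 | 2-(1,3-oxazol-5-ylmethyl)-1,3-oxazole-4-carbaldehyde | O=Cc1coc(Cc2cnco2)n1 | intermediate
8 | acetaldehyde | CC=O | starting material
9 | (3R)-3-hydroxy-3-[2-(1,3-oxazol-5-ylmethyl)-1,3-oxazol-4-yl]propanal | O=CC[C@@H](O)c1coc(Cc2cnco2)n1 | intermediate
10 | (3R)-3-[(tert-butyldimethylsilyl)oxy]-3-[2-(1,3-oxazol-5-ylmethyl)-1,3-oxazol-4-yl]propanal | O=CC[C@@H](O[Si](C)(C)C(C)(C)C)c1coc(Cc2cnco2)n1 | intermediate
11 | hydroxyacetone (1-hydroxypropan-2-one) | CC(=O)CO | starting material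
12 | tetradecanoyl chloride | CCCCCCCCCCCCCC(=O)Cl | starting material
13 | 2-oxopropyl tetradecanoate | CCCCCCCCCCCCCC(=O)OCC(C)=O | intermediate
14 | (3S,4S,6R)-6-[(tert-butyldimethylsilyl)oxy]-4-hydroxy-6-[2-(1,3-oxazol-5-ylmethyl)-1,3-oxazol-4-yl]-2-oxohexan-3-yl tetradecanoate | CCCCCCCCCCCCCC(=O)O[C@H](C(C)=O)[C@@H](O)C[C@@H](O[Si](C)(C)C(C)(C)C)c1coc(Cc2cnco2)n1 | intermediate
15 | (2S,3R,4S,6R)-6-[(tert-butyldimethylsilyl)oxy]-2,4-dihydroxy-6-[2-(1,3-oxazol-5-ylmethyl)-1,3-oxazol-4-yl]hexan-3-yl tetradecanoate | CCCCCCCCCCCCCC(=O)O[C@H]([C@H](C)O)[C@@H](O)C[C@@H](O[Si](C)(C)C(C)(C)C)c1coc(Cc2cnco2)n1 | intermediate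
16 | (2S,3R,4S,6R)-2,4,6-trihydroxy-6-[2-(1,3-oxazol-5-ylmethyl)-1,3-oxazol-4-yl]hexan-3-yl tetradecanoate (CNP0268144.1) | CCCCCCCCCCCCCC(=O)O[C@H]([C@H](C)O)[C@@H](O)C[C@@H](O)c1coc(Cc2cnco2)n1 | target

**Step count**
Total steps: 7. Longest linear sequence: 6 (steps 1, 2, 3, 4, 6, 7); step 5 is a one-step side branch.

**Three steps most likely to fail**

Step 6 (the proposed new aldol). The risks are reaction on the methyl side of 13, a modest anti/syn ratio with an α-unbranched acceptor, self-aldol or β-elimination of 10, and a 1,2-acyl shift in 14. The fallback uses known chemistry, sets out from 10 and returns at 16. L-Proline (30 mol%) and hydroxyacetone 11 in DMSO give the anti-diol ketone (3S,4S,6R)-6-[(tert-butyldimethylsilyl)oxy]-3,4-dihydroxy-6-[2-(1,3-oxazol-5-ylmethyl)-1,3-oxazol-4-yl]hexan-2-one F1; this is the established anti-selective proline aldol of hydroxyacetone, with the same facial sense. Me4NBH(OAc)3 in MeCN/AcOH reduces it to the triol (2S,3R,4S,6R)-6-[(tert-butyldimethylsilyl)oxy]-6-[2-(1,3-oxazol-5-ylmethyl)-1,3-oxazol-4-yl]hexane-2,3,4-triol F2. t-Bu2Si(OTf)2 with 2,6-lutidine ties the 1,3-related C2 and C4 hydroxyls into the six-membered 2,4-O-(di-tert-butylsilylene) derivative of F2 with free 3-OH F3. Tetradecanoyl chloride 12 with pyridine and DMAP then gives the 3-O-tetradecanoyl derivative of that silylene F4, and HF·pyridine in THF removes both silicon groups to give 16.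

Step 4 (acetaldehyde cross-aldol with in-situ silylation). The risks are the modest electrophilicity of 7 and dehydration of 9 to the enal before or during silylation. The fallback sets out from 7 and returns at 10. Chiral phosphoric acid-catalysed allylboration of 7 with allylboronic acid pinacol ester, using (R)-3,3'-bis(2,4,6-triisopropylphenyl)-1,1'-binaphthyl-2,2'-diyl hydrogen phosphate (5 mol%) in toluene at −30 °C, gives the homoallylic alcohol (1R)-1-[2-(1,3-oxazol-5-ylmethyl)-1,3-oxazol-4-yl]but-3-en-1-ol F5. TBSCl and imidazole in DMF give its tert-butyldimethylsilyl ether F6. Ozonolysis (O3, CH2Cl2/MeOH, −78 °C, then PPh3) cleaves the alkene to 10.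

Step 7 (directed reduction and desilylation). The risks are eroded anti selectivity next to the acyloxy group and myristate migration on the borate or during HF treatment. The fallback sets out from 14 and returns at 16. Et3SiOTf with 2,6-lutidine at −78 °C caps the C4 hydroxyl to give the 4-O-triethylsilyl ether of 14 F7. Non-directed reduction with LiBH(s-Bu)3 in THF at −78 °C (AcOH quench at −78 °C) follows polar Felkin–Anh control, with hydride anti to the C3 acyloxy group, to give the 2,3-syn alcohol (2S,3R,4S,6R)-6-[(tert-butyldimethylsilyl)oxy]-2-hydroxy-6-[2-(1,3-oxazol-5-ylmethyl)-1,3-oxazol-4-yl]-4-[(triethylsilyl)oxy]hexan-3-yl tetradecanoate F8. HF·pyridine in THF/pyridine at 0 °C removes both silyl ethers to give 16.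

**Further compounds**
F1 | step 6 | (3S,4S,6R)-6-[(tert-butyldimethylsilyl)oxy]-3,4-dihydroxy-6-[2-(1,3-oxazol-5-ylmethyl)-1,3-oxazol-4-yl]hexan-2-one | O[C@H](C(C)=O)[C@@H](O)C[C@@H](O[Si](C)(C)C(C)(C)C)c1coc(Cc2cnco2)n1
F2 | step 6 | (2S,3R,4S,6R)-6-[(tert-butyldimethylsilyl)oxy]-6-[2-(1,3-oxazol-5-ylmethyl)-1,3-oxazol-4-yl]hexane-2,3,4-triol | O[C@H]([C@H](C)O)[C@@H](O)C[C@@H](O[Si](C)(C)C(C)(C)C)c1coc(Cc2cnco2)n1
F3 | step 6 | 2,4-O-(di-tert-butylsilylene) derivative of F2 (1,3,2-dioxasilinane, free 3-OH) | O[C@H]([C@H](C)O[Si](C(C)(C)C)(C(C)(C)C)O3)[C@@H]3C[C@@H](O[Si](C)(C)C(C)(C)C)c1coc(Cc2cnco2)n1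
F4 | step 6 | 3-O-tetradecanoyl derivative of F3 | CCCCCCCCCCCCCC(=O)O[C@H]([C@H](C)O[Si](C(C)(C)C)(C(C)(C)C)O3)[C@@H]3C[C@@H](O[Si](C)(C)C(C)(C)C)c1coc(Cc2cnco2)n1
F5 | step 4 | (1R)-1-[2-(1,3-oxazol-5-ylmethyl)-1,3-oxazol-4-yl]but-3-en-1-ol | C=CC[C@@H](O)c1coc(Cc2cnco2)n1
F6 | step 4 | 4-{(1R)-1-[(tert-butyldimethylsilyl)oxy]but-3-en-1-yl}-2-(1,3-oxazol-5-ylmethyl)-1,3-oxazole | C=CC[C@@H](O[Si](C)(C)C(C)(C)C)c1coc(Cc2cnco2)n1
F7 | step 7 | (3S,4S,6R)-6-[(tert-butyldimethylsilyl)oxy]-6-[2-(1,3-oxazol-5-ylmethyl)-1,3-oxazol-4-yl]-2-oxo-4-[(triethylsilyl)oxy]hexan-3-yl tetradecanoate | CCCCCCCCCCCCCC(=O)O[C@H](C(C)=O)[C@@H](O[Si](CC)(CC)CC)C[C@@H](O[Si](C)(C)C(C)(C)C)c1coc(Cc2cnco2)n1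
F8 | step 7 | (2S,3R,4S,6R)-6-[(tert-butyldimethylsilyl)oxy]-2-hydroxy-6-[2-(1,3-oxazol-5-ylmethyl)-1,3-oxazol-4-yl]-4-[(triethylsilyl)oxy]hexan-3-yl tetradecanoate | CCCCCCCCCCCCCC(=O)O[C@H]([C@H](C)O)[C@@H](O[Si](CC)(CC)CC)C[C@@H](O[Si](C)(C)C(C)(C)C)c1coc(Cc2cnco2)n1
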